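## Retrosynthetic overview

1. Last come the 1(10)-epoxidation of a germacra-1(10),4,11(13)-trien-12,6-olide, preceded by α-methylenation of the lactone and exchange of the C3 silyl ether for the benzoate.
2. The γ-lactone and the O8 ester come from an 8-hydroxy-6-ketone by an Evans–Tishchenko reaction with (2S,3S)-2,3-dimethyloxirane-2-carbaldehyde (sets C6, acylates O8), then lactonisation of the C7 acetate arm onto O6.
3. The ten-membered ring (key step) comes from an anionic oxy-Cope [3,3] rearrangement of a 1-[(Z)-2-alkoxyvinyl]-6-isopropenylcyclohex-2-en-1-ol, which forms C8–C9, sets C8, gives the 1(10)E alkene and keeps the 4Z alkene; the enolate is alkylated at C7.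
4. The cyclohexenol comes from (S)-carvone (Luche reduction, silylation, allylic oxidation) plus (Z)-2-(4-methoxybenzyloxy)vinyllithium; the aldehyde comes from ethyl (S)-3-hydroxybutanoate (Fráter–Seebach methylation and hydroxylation, diol to oxirane, reduction).
5. Ring order: carvone six-membered ring (bought), side-chain oxirane (separate branch), ten-membered carbocycle, γ-lactone, 1,10-oxirane.

Assumption: (S)-(+)-carvone, 4-methoxybenzyl alcohol and ethyl (S)-3-hydroxybutanoate are bought; ten-membered-ring compounds carry germacrane numbering (ring C1–C10, C14 on C10, C15 on C4, C11–C13 on C7).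

## Route

Step 1
Reactants: 1 (S)-(+)-carvone
Product: 2 (1S,5S)-2-methyl-5-(prop-1-en-2-yl)cyclohex-2-en-1-ol (cis-carveol)
Conditions: NaBH4, CeCl3·7H2O, MeOH, −78 → 0 °C
Reagents that add atoms: none
Why: Luche 1,2-reduction; axial hydride attack on the half-chair enone with equatorial isopropenyl gives the cis alcohol (about 95:5), so the bought C5 (S) centre sets the carbinol (S, the future C3).

Step 2
Reactants: 2 cis-carveol
Product: 3 tert-butyldimethyl{[(1S,5S)-2-methyl-5-(prop-1-en-2-yl)cyclohex-2-en-1-yl]oxy}silane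
Conditions: TBSCl, imidazole, DMF, rt
Reagents that add atoms: tert-butyldimethylsilyl chloride CC(C)(C)[Si](C)(C)Cl
Why: Silylation of the secondary allylic alcohol gives an ether that survives the organolithium, potassium amide, oxidant and Lewis acid steps that follow; no stereocentre is touched.

Step 3
Reactants: 3 silyl ether of cis-carveol
Product: 4 (4S,6S)-4-(tert-butyldimethylsilyloxy)-3-methyl-6-(prop-1-en-2-yl)cyclohex-2-en-1-one
Conditions: t-BuOOH (5 equiv), Rh2(cap)4 (dirhodium tetrakis(caprolactamate), 1 mol %), K2CO3, CH2Cl2, rt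
Reagents that add atoms: tert-butyl hydroperoxide CC(C)(C)OO
Why: Radical allylic C–H oxidation at the only ring methylene allylic to the trisubstituted alkene, the carbinol C–H being shielded by the silyl ether; both stereocentres are kept, the cis-4,6 arrangement also being the stable one at the new α-centre.

Step 4
Reactants: 5 4-methoxybenzyl alcohol
Product: 6 4-methoxybenzyl vinyl ether
Conditions: ethyl vinyl ether (20 equiv), Pd(OAc)2 (2 mol %), 1,10-phenanthroline (2 mol %), rt
Reagents that add atoms: ethyl vinyl ether C=COCC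
Why: Palladium-diacetate-catalysed transfer vinylation (transetherification) driven by the excess of ethyl vinyl ether; no stereocentre.

Step 5
Reactants: 6 4-methoxybenzyl vinyl ether
Product: 8 (Z)-1-bromo-2-[(4-methoxybenzyl)oxy]ethene, via dibromo ether 7 (not isolated)
Conditions: Br2, CH2Cl2, −78 °C; then i-Pr2NEt, −78 °C → rt
Reagents that add atoms: bromine BrBr
Why: Bromine addition to the enol ether, then amine-mediated dehydrobromination through the labile α-bromo ether, gives the 2-bromovinyl ether; the cis (Z) isomer is favoured (cis effect of 1-alkoxy-2-haloethenes) and is separated from minor E isomer on Et3N-deactivated silica.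

Step 6
Reactants: 8 (Z)-1-bromo-2-[(4-methoxybenzyl)oxy]ethene; 4 silyloxy enone
Product: 10 (1S,4S,6S)-4-(tert-butyldimethylsilyloxy)-1-{(Z)-2-[(4-methoxybenzyl)oxy]ethenyl}-3-methyl-6-(prop-1-en-2-yl)cyclohex-2-en-1-ol, via vinyllithium 9 (not isolated)
Conditions: 8, t-BuLi (2 equiv), Et2O, −78 °C; then 4, THF, −78 °C; H2O
Reagents that add atoms: none
Why: Bromine–lithium exchange with retention of the Z geometry, then 1,2-addition to the enone carbonyl anti to the adjacent isopropenyl group, gives the trans-1,2-dialkenyl carbinol (OH cis to isopropenyl, new centre S) under substrate control.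

Step 7
Reactants: 10 dialkenyl carbinol
Product: 13 tert-butyl 2-[(3S,7R,8R,1(10)E,4Z)-3-(tert-butyldimethylsilyloxy)-8-(4-methoxybenzyloxy)-4,10-dimethyl-6-oxocyclodeca-1(10),4-dien-7-yl]acetate, via potassium alkoxide 11 (not isolated), via potassium enolate 12 (not isolated)
Conditions: KN(SiMe3)2 (1.1 equiv), 18-crown-6, THF, 0 °C → rt; then BrCH2CO2t-Bu, −78 °C
Reagents that add atoms: tert-butyl bromoacetate CC(C)(C)OC(=O)CBr
Why: Anionic oxy-Cope [3,3]-sigmatropic rearrangement through a chair transition state with the ring bonds C1–C2 and C6–C5 pseudo-equatorial forms C8–C9 and the ten-membered ring, gives the 1(10)E alkene, keeps the 4Z alkene and transfers the S configuration of the isopropenyl-bearing carbon to C8 (R, the Z-alkoxy group pseudo-axial); the enolate is then alkylated at C7 on its outer face, cis to the C8 oxygen (7R).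

Step 8
Reactants: 13 keto ester
Product: 14 tert-butyl 2-[(3S,7R,8R,1(10)E,4Z)-3-(tert-butyldimethylsilyloxy)-8-hydroxy-4,10-dimethyl-6-oxocyclodeca-1(10),4-dien-7-yl]acetate
Conditions: DDQ (1.3 equiv), CH2Cl2/pH 7 buffer (10:1), 0 °C
Reagents that add atoms: none
Why: Oxidative cleavage of the 4-methoxybenzyl ether by hydride abstraction under neutral buffered conditions frees the C8 hydroxyl without β-elimination or loss of the silyl ether, and the tert-butyl ester resists lactonisation onto O8.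

Step 9
Reactants: 15 ethyl (S)-3-hydroxybutanoate
Product: 17 ethyl (2S,3S)-3-hydroxy-2-methylbutanoate, via dilithio dianion 16 (not isolated)
Conditions: LiN(i-Pr)2 (2.1 equiv), THF, −50 → −20 °C; MeI, DMPU, −78 → 0 °C; H2O
Reagents that add atoms: iodomethane CI
Why: Fráter–Seebach alkylation; methyl iodide attacks the lithium-chelated dianion anti to the C3 methyl group, so the bought C3 (S) centre sets C2 (S, anti, at least 95:5).

Step 10
Reactants: 17 ethyl (2S,3S)-3-hydroxy-2-methylbutanoate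
Product: 19 ethyl (2S,3S)-2,3-dihydroxy-2-methylbutanoate, via dilithio dianion 18 (not isolated)
Conditions: LiN(i-Pr)2 (2.2 equiv), THF, −78 → −20 °C; MoO5·pyridine·HMPA, −78 → −40 °C; aq. Na2SO3
Reagents that add atoms: oxodiperoxymolybdenum(pyridine)(hexamethylphosphoric triamide) O=[Mo]12(OO1)OO2.c1ccncc1.CN(C)P(=O)(N(C)C)N(C)C
Why: Vedejs enolate hydroxylation in the Fráter–Seebach manner; the electrophilic peroxo oxygen enters the chelated tetrasubstituted enolate on the same face as the earlier methylation, anti to the C3 methyl, giving the erythro (2S,3S) diol.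

Step 11
Reactants: 19 ethyl (2S,3S)-2,3-dihydroxy-2-methylbutanoate
Product: 22 ethyl (2S,3S)-2,3-dimethyloxirane-2-carboxylate, via cyclic orthoacetate 20 (not isolated), via acetoxy bromide 21 (not isolated)
Conditions: MeC(OMe)3, PPTS (cat.), CH2Cl2, rt; AcBr, CH2Cl2, 0 °C; K2CO3, EtOH, rt
Reagents that add atoms: none
Why: Kolb–Sharpless diol-to-epoxide sequence; bromide opens the acetoxonium ion at the secondary C3 with inversion and the C2 alkoxide freed by ethanolysis displaces bromide with a second inversion, so the diol configuration is kept and the ester ends cis to the C3 methyl (epoxyangelate).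

Step 12
Reactants: 22 ethyl (2S,3S)-2,3-dimethyloxirane-2-carboxylate
Product: 23 (2S,3S)-2,3-dimethyloxirane-2-carbaldehyde
Conditions: i-Bu2AlH (1.05 equiv), CH2Cl2, −78 °C; Na2SO4·10H2O
Reagents that add atoms: none
Why: Partial reduction of the hindered α-quaternary ester stops at the aluminium hemiacetal at −78 °C, which releases the aldehyde on work-up; neither oxirane centre is affected and the volatile aldehyde is used as a solution.

Step 13
Reactants: 14 hydroxy keto ester; 23 (2S,3S)-2,3-dimethyloxirane-2-carbaldehyde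
Product: 25 (3S,6R,7R,8R,1(10)E,4Z)-3-(tert-butyldimethylsilyloxy)-8-[(2S,3S)-2,3-dimethyloxirane-2-carbonyloxy]-13-norgermacra-1(10),4-dien-12,6-olide, via hydroxy tert-butyl ester 24 (not isolated)
Conditions: SmI2 (0.3 equiv), 23 (3 equiv), THF, −10 °C; then TsOH·H2O (0.1 equiv), CH2Cl2, rt
Reagents that add atoms: none
Why: Evans–Tishchenko reduction; the samarium-bound hemiacetal of the C8 hydroxyl and aldehyde 23 delivers hydride intramolecularly to the C6 ketone, giving the 1,3-anti alcohol (6R, O6 α) with the epoxyangeloyl group left on O8, and acid-catalysed transesterification of the C6 hydroxyl with the tert-butyl ester closes the trans-fused γ-lactone.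

Step 14
Reactants: 25 lactone silyl ether
Product: 26 (3S,6R,7R,8R,1(10)E,4Z)-8-[(2S,3S)-2,3-dimethyloxirane-2-carbonyloxy]-3-hydroxy-13-norgermacra-1(10),4-dien-12,6-olide
Conditions: Bu4NF, AcOH (1:1), THF, 0 °C → rt
Reagents that add atoms: none
Why: Buffered fluoride desilylation (strong Si–F bond) frees the allylic C3 hydroxyl while the lactone, the oxirane ester and the alkenes stay intact.

Step 15
Reactants: 26 lactone alcohol
Product: 27 (3S,6R,7R,8R,1(10)E,4Z)-3-benzoyloxy-8-[(2S,3S)-2,3-dimethyloxirane-2-carbonyloxy]-13-norgermacra-1(10),4-dien-12,6-olide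
Conditions: BzCl, pyridine, DMAP (cat.), CH2Cl2, 0 °C → rt
Reagents that add atoms: benzoyl chloride O=C(Cl)c1ccccc1
Why: DMAP-catalysed O-acylation with retention at C3, which carries the S configuration bought in carvone.

Step 16
Reactants: 27 lactone benzoate
Product: 31 (3S,6R,7R,8R,1(10)E,4Z)-3-benzoyloxy-8-[(2S,3S)-2,3-dimethyloxirane-2-carbonyloxy]germacra-1(10),4,11(13)-trien-12,6-olide, via lithium enolate 28 (not isolated), via Mannich base 29 (not isolated), via ammonium iodide 30 (not isolated)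
Conditions: LiN(SiMe3)2 (1.2 equiv), THF, −78 °C; CH2=NMe2+ I−, −78 °C → rt; MeI, MeOH, rt; aq. NaHCO3, CH2Cl2
Reagents that add atoms: dimethylmethyleneammonium iodide C=[N+](C)C.[I-]
Why: α-Methylenation of the lactone by Mannich reaction of its enolate (the only enolisable ester, the other two lacking α-hydrogens), N-methylation and Hofmann-type elimination; C11 becomes sp2, so no new stereocentre remains.

Step 17
Reactants: 31 trienolide
Product: 32 (1R,3S,6R,7R,8R,10R,4Z)-3-benzoyloxy-1,10-epoxy-8-[(2S,3S)-2,3-dimethyloxirane-2-carbonyloxy]germacra-4,11(13)-dien-12,6-olide (CNP0324463.3)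
Conditions: mCPBA (1.1 equiv), NaHCO3, CH2Cl2, 0 °C
Reagents that add atoms: 3-chloroperoxybenzoic acid OOC(=O)c1cccc(Cl)c1
Why: Prilezhaev epoxidation; the electron-rich unconjugated 1(10)-E alkene reacts before the oxygen-flanked 4,5-alkene and the acrylate 11,13-alkene, and attack on its exposed outer face in the C14-β ring conformer gives the trans (1R,10R) oxirane stereospecifically.

## Compound list

1 | (S)-(+)-carvone, (5S)-2-methyl-5-(prop-1-en-2-yl)cyclohex-2-en-1-one | CC1=CC[C@H](C(C)=C)CC1=O | starting material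
2 | (1S,5S)-2-methyl-5-(prop-1-en-2-yl)cyclohex-2-en-1-ol (cis-carveol) | O[C@H]1C[C@@H](C(C)=C)CC=C1C | intermediate
3 | tert-butyldimethylsilyl ether of 2 | CC(C)(C)[Si](C)(C)O[C@H]1C[C@@H](C(C)=C)CC=C1C | intermediate
4 | (4S,6S)-4-(tert-butyldimethylsilyloxy)-3-methyl-6-(prop-1-en-2-yl)cyclohex-2-en-1-one | CC(C)(C)[Si](C)(C)O[C@H]1C[C@@H](C(C)=C)C(=O)C=C1C | intermediate
5 | 4-methoxybenzyl alcohol | COc1ccc(CO)cc1 | starting material
6 | 4-methoxybenzyl vinyl ether | C=COCc1ccc(OC)cc1 | intermediate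
7 | 1-[(1,2-dibromoethoxy)methyl]-4-methoxybenzene (racemic) | COc1ccc(COC(Br)CBr)cc1 | intermediate
8 | (Z)-1-bromo-2-[(4-methoxybenzyl)oxy]ethene | COc1ccc(CO/C=C\Br)cc1 | intermediate
9 | (Z)-2-[(4-methoxybenzyl)oxy]ethenyllithium | COc1ccc(CO/C=C\[Li])cc1 | intermediate
10 | (1S,4S,6S)-4-(tert-butyldimethylsilyloxy)-1-{(Z)-2-[(4-methoxybenzyl)oxy]ethenyl}-3-methyl-6-(prop-1-en-2-yl)cyclohex-2-en-1-ol (OH cis to isopropenyl and to OTBS) | CC(C)(C)[Si](C)(C)O[C@H]1C[C@@H](C(C)=C)[C@](O)(/C=C\OCc2ccc(OC)cc2)C=C1C | intermediate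
11 | potassium alkoxide of 10 | CC(C)(C)[Si](C)(C)O[C@H]1C[C@@H](C(C)=C)[C@]([O-])(/C=C\OCc2ccc(OC)cc2)C=C1C.[K+] | intermediate
12 | potassium (3S,8R,1(10)E,4Z)-3-(tert-butyldimethylsilyloxy)-8-(4-methoxybenzyloxy)-4,10-dimethylcyclodeca-1(10),4,6-trien-6-olate (O− cis to C8) | C1/C(C)=C/C[C@H](O[Si](C)(C)C(C)(C)C)/C(C)=C\C([O-])=C\[C@@H]1OCc1ccc(OC)cc1.[K+] | intermediate
13 | tert-butyl 2-[(3S,7R,8R,1(10)E,4Z)-3-(tert-butyldimethylsilyloxy)-8-(4-methoxybenzyloxy)-4,10-dimethyl-6-oxocyclodeca-1(10),4-dien-7-yl]acetate | CC(C)(C)OC(=O)C[C@H]1C(=O)/C=C(/C)[C@@H](O[Si](C)(C)C(C)(C)C)C/C=C(\C)C[C@H]1OCc1ccc(OC)cc1 | intermediate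
14 | tert-butyl 2-[(3S,7R,8R,1(10)E,4Z)-3-(tert-butyldimethylsilyloxy)-8-hydroxy-4,10-dimethyl-6-oxocyclodeca-1(10),4-dien-7-yl]acetate | CC(C)(C)OC(=O)C[C@H]1C(=O)/C=C(/C)[C@@H](O[Si](C)(C)C(C)(C)C)C/C=C(\C)C[C@H]1O | intermediate
15 | ethyl (S)-3-hydroxybutanoate | CCOC(=O)C[C@H](C)O | starting material
16 | dilithio dianion of 15 (chelated enolate alkoxide) | CCO/C([O-])=C/[C@H](C)[O-].[Li+].[Li+] | intermediate
17 | ethyl (2S,3S)-3-hydroxy-2-methylbutanoate | CCOC(=O)[C@@H](C)[C@H](C)O | intermediate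
18 | dilithio dianion of 17 | CCO/C([O-])=C(\C)[C@H](C)[O-].[Li+].[Li+] | intermediate
19 | ethyl (2S,3S)-2,3-dihydroxy-2-methylbutanoate | CCOC(=O)[C@@](C)(O)[C@H](C)O | intermediate
20 | ethyl (4S,5S)-2-methoxy-2,4,5-trimethyl-1,3-dioxolane-4-carboxylate (C2 epimers) | CCOC(=O)[C@@]1(C)OC(C)(OC)O[C@H]1C | intermediate
21 | ethyl (2R,3R)-2-acetoxy-3-bromo-2-methylbutanoate | CCOC(=O)[C@@](C)(OC(C)=O)[C@@H](C)Br | intermediate
22 | ethyl (2S,3S)-2,3-dimethyloxirane-2-carboxylate | CCOC(=O)[C@@]1(C)O[C@H]1C | intermediate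
23 | (2S,3S)-2,3-dimethyloxirane-2-carbaldehyde | O=C[C@@]1(C)O[C@H]1C | intermediate
24 | tert-butyl 2-[(3S,6R,7S,8R,1(10)E,4Z)-3-(tert-butyldimethylsilyloxy)-8-[(2S,3S)-2,3-dimethyloxirane-2-carbonyloxy]-6-hydroxy-4,10-dimethylcyclodeca-1(10),4-dien-7-yl]acetate (6α-OH, 8β-acyloxy; 7S only because the CIP ranking changes, same geometry as 13) | CC(C)(C)OC(=O)C[C@H]1[C@H](O)/C=C(/C)[C@@H](O[Si](C)(C)C(C)(C)C)C/C=C(\C)C[C@H]1OC(=O)[C@@]1(C)O[C@H]1C | intermediate
25 | (3S,6R,7R,8R,1(10)E,4Z)-3-(tert-butyldimethylsilyloxy)-8-[(2S,3S)-2,3-dimethyloxirane-2-carbonyloxy]-13-norgermacra-1(10),4-dien-12,6-olide | C1C(=O)O[C@@H]2/C=C(/C)[C@@H](O[Si](C)(C)C(C)(C)C)C/C=C(\C)C[C@@H](OC(=O)[C@@]3(C)O[C@H]3C)[C@@H]12 | intermediate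
26 | (3S,6R,7R,8R,1(10)E,4Z)-8-[(2S,3S)-2,3-dimethyloxirane-2-carbonyloxy]-3-hydroxy-13-norgermacra-1(10),4-dien-12,6-olide | C1C(=O)O[C@@H]2/C=C(/C)[C@@H](O)C/C=C(\C)C[C@@H](OC(=O)[C@@]3(C)O[C@H]3C)[C@@H]12 | intermediate
27 | (3S,6R,7R,8R,1(10)E,4Z)-3-benzoyloxy-8-[(2S,3S)-2,3-dimethyloxirane-2-carbonyloxy]-13-norgermacra-1(10),4-dien-12,6-olide | C1C(=O)O[C@@H]2/C=C(/C)[C@@H](OC(=O)c3ccccc3)C/C=C(\C)C[C@@H](OC(=O)[C@@]3(C)O[C@H]3C)[C@@H]12 | intermediate
28 | lithium enolate of 27 (C11=C12–O−) | [Li+].C1=C([O-])O[C@@H]2/C=C(/C)[C@@H](OC(=O)c3ccccc3)C/C=C(\C)C[C@@H](OC(=O)[C@@]3(C)O[C@H]3C)[C@@H]12 | intermediate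
29 | 11-(dimethylaminomethyl) derivative of 27 (Mannich base, C11 epimers) | CN(C)CC1C(=O)O[C@@H]2/C=C(/C)[C@@H](OC(=O)c3ccccc3)C/C=C(\C)C[C@@H](OC(=O)[C@@]3(C)O[C@H]3C)[C@@H]12 | intermediate
30 | trimethylammonium iodide of 29 | C[N+](C)(C)CC1C(=O)O[C@@H]2/C=C(/C)[C@@H](OC(=O)c3ccccc3)C/C=C(\C)C[C@@H](OC(=O)[C@@]3(C)O[C@H]3C)[C@@H]12.[I-] | intermediate
31 | (3S,6R,7R,8R,1(10)E,4Z)-3-benzoyloxy-8-[(2S,3S)-2,3-dimethyloxirane-2-carbonyloxy]germacra-1(10),4,11(13)-trien-12,6-olide | C=C1C(=O)O[C@@H]2/C=C(/C)[C@@H](OC(=O)c3ccccc3)C/C=C(\C)C[C@@H](OC(=O)[C@@]3(C)O[C@H]3C)[C@@H]12 | intermediate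
32 | (1R,3S,6R,7R,8R,10R,4Z)-3-benzoyloxy-1,10-epoxy-8-[(2S,3S)-2,3-dimethyloxirane-2-carbonyloxy]germacra-4,11(13)-dien-12,6-olide, CNP0324463.3 | C=C1C(=O)O[C@@H]2/C=C(/C)[C@@H](OC(=O)c3ccccc3)C[C@H]3O[C@]3(C)C[C@@H](OC(=O)[C@@]3(C)O[C@H]3C)[C@@H]12 | target

## Step count and risks

Total step count: 17 (steps 1–17). Longest linear sequence: 11 steps (1, 2, 3, 6, 7, 8, 13, 14, 15, 16, 17, from carvone 1 to 32).

Steps most likely to fail:

Step 3 (allylic oxidation). The tertiary C–H next to the isopropenyl group, the carbinol C–H and two allylic methyls compete with the ring methylene, and the product has a base-labile α-centre. The fallback sets out from 2 and returns at 4. Hydroxyl-directed epoxidation of 2 (VO(acac)2, t-BuOOH) gives the cis-epoxy alcohol F1. Silylation (TBSCl, imidazole) gives the epoxy silyl ether F2. Trans-diaxial opening at the secondary oxirane carbon with PhSeNa gives the hydroxy selenide F3. H2O2 oxidises this to the selenoxide F4, which eliminates in the flask, away from the carbinol, to the tertiary allylic alcohol F5. Pyridinium chlorochromate (C5H5NH)[CrO3Cl] then effects the Dauben–Babler oxidative 1,3-transposition to enone 4.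

Step 7 (oxy-Cope and alkylation). The Z-alkoxy group must sit pseudo-axial in the chair (leakage through a boat would give the C8 epimer), the enolate 12 can lose 4-methoxybenzyl oxide, and the alkylation must be C-selective, single and on the outer face. The fallback sets out from 10 and returns at 13. Silylation of 10 (TMSCl, imidazole) gives the trimethylsilyl ether F6. A neutral thermal siloxy-Cope rearrangement (toluene, 200 °C, sealed, base-washed glass) gives the ring-expanded silyl enol ether F7, which can be purified. MeLi then releases the lithium enolate F8 cleanly at low temperature, and alkylation with tert-butyl bromoacetate in THF/DMPU gives 13.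

Step 13 (Evans–Tishchenko). The α-quaternary epoxy aldehyde is a hindered hydride donor and its oxirane may not tolerate the samarium species. The fallback sets out from 14 (and 22) and returns at 25. Hydroxyl-directed reduction of 14 with Me4NBH(OAc)3 (MeCN/AcOH, −30 °C) gives the anti-6,8-diol F9. TsOH·H2O closes the trans-6,12-lactone to give the 8-hydroxy lactone F10. Saponification of 22 (LiOH, THF/H2O) gives the epoxyangelic acid F11. Activation with 2,4,6-trichlorobenzoyl chloride and Et3N gives the mixed anhydride F12, which acylates F10 with DMAP to give 25.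

## Further compounds

F1 | step 3 | cis-2,3-epoxy-cis-carveol (oxirane on the hydroxyl face) | O[C@H]1C[C@@H](C(C)=C)C[C@H]2O[C@@]12C
F2 | step 3 | tert-butyldimethylsilyl ether of F1 | CC(C)(C)[Si](C)(C)O[C@H]1C[C@@H](C(C)=C)C[C@H]2O[C@@]12C
F3 | step 3 | trans-diaxial hydroxy selenide (tertiary OH on C2, PhSe on C3) | CC(C)(C)[Si](C)(C)O[C@H]1C[C@@H](C(C)=C)C[C@H]([Se]c2ccccc2)[C@@]1(C)O
F4 | step 3 | selenoxide of F3 | CC(C)(C)[Si](C)(C)O[C@H]1C[C@@H](C(C)=C)C[C@H]([Se](=O)c2ccccc2)[C@@]1(C)O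
F5 | step 3 | tertiary allylic alcohol, 6-(tert-butyldimethylsilyloxy)-1-methyl-4-(prop-1-en-2-yl)cyclohex-2-en-1-ol (OH cis to OTBS) | CC(C)(C)[Si](C)(C)O[C@H]1C[C@@H](C(C)=C)C=C[C@@]1(C)O
F6 | step 7 | trimethylsilyl ether of 10 | CC(C)(C)[Si](C)(C)O[C@H]1C[C@@H](C(C)=C)[C@](O[Si](C)(C)C)(/C=C\OCc2ccc(OC)cc2)C=C1C
F7 | step 7 | trimethylsilyl enol ether of the ring-expanded ketone (6-silyloxy-1(10),4,6-triene) | C1/C(C)=C/C[C@H](O[Si](C)(C)C(C)(C)C)/C(C)=C\C(O[Si](C)(C)C)=C\[C@@H]1OCc1ccc(OC)cc1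
F8 | step 7 | lithium enolate corresponding to 12 | [Li+].C1/C(C)=C/C[C@H](O[Si](C)(C)C(C)(C)C)/C(C)=C\C([O-])=C\[C@@H]1OCc1ccc(OC)cc1
F9 | step 13 | anti-6,8-diol, tert-butyl 2-[(3S,6R,7R,8R)-3-(tert-butyldimethylsilyloxy)-6,8-dihydroxy-4,10-dimethylcyclodeca-1(10)E,4Z-dien-7-yl]acetate | CC(C)(C)OC(=O)C[C@H]1[C@H](O)/C=C(/C)[C@@H](O[Si](C)(C)C(C)(C)C)C/C=C(\C)C[C@H]1O
F10 | step 13 | 8β-hydroxy lactone, (3S,6R,7R,8R)-3-(tert-butyldimethylsilyloxy)-8-hydroxy-13-norgermacra-1(10)E,4Z-dien-12,6-olide | C1C(=O)O[C@@H]2/C=C(/C)[C@@H](O[Si](C)(C)C(C)(C)C)C/C=C(\C)C[C@@H](O)[C@@H]12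
F11 | step 13 | (2S,3S)-2,3-dimethyloxirane-2-carboxylic acid (epoxyangelic acid) | OC(=O)[C@@]1(C)O[C@H]1C
F12 | step 13 | mixed anhydride of F11 with 2,4,6-trichlorobenzoic acid | O=C(OC(=O)c1c(Cl)cc(Cl)cc1Cl)[C@@]1(C)O[C@H]1C
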